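One turnover was my unit: each pass of the catalyst spends one reagent and leaves one by-product in the flask, and that by-product then competes for substrate. Before the next run I had to decide whether to keep the flask's 10 mol% of free catalyst or charge more.

    substrate + by-product → side product (k1 = 0.0558 M⁻¹ min⁻¹)
    reagent + free catalyst ⇌ catalyst intermediate A (K2 = 6.4 M⁻¹, k2 = 5.02 M⁻¹ min⁻¹)
    catalyst intermediate D → catalyst intermediate E (k3 = 0.0369 min⁻¹)
    substrate + catalyst intermediate C → catalyst intermediate D (k4 = 1.17 M⁻¹ min⁻¹)
    catalyst intermediate B → catalyst intermediate C (k5 = 0.0758 min⁻¹)
    catalyst intermediate A ⇌ by-product + catalyst intermediate B (K6 = 0.011 M, k6 = 0.0962 min⁻¹)
    catalyst intermediate E ⇌ free catalyst + target (K7 = 0.024 M, k7 = 0.0327 min⁻¹)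

substrate 0.020 M; reagent 3.00 equiv; free catalyst 10 mol%; time 10 d

* why nothing more happens at 10 d, or that something still does (forward and back rates have come level / no working catalyst is left / it is still moving / the reagent has run out first / all of the substrate has reacted)
* part of the substrate gone at 10 d
* the target standing at 10 d, as a percentage of the substrate charged
* the side product standing at 10 d, as a percentage of the substrate charged
* amount of target if the flask were left three thousand times as long, in percent of the substrate charged

- the reaction counts as stopped when no species that holds the substrate changes by six tenths of a point or more over the second half of the time
- run time (flask): 10 d

Substrate has two takers, catalyst intermediate C and by-product, and I set the zero of my scale at the even split between them. First I needed the catalyst's position. I took mean stays from forward steps alone, with substrate at the midpoint of its charge and reagent as charged: 85.5 min in catalyst intermediate C and 84.6 min summed over the other forms.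

share of catalyst as intermediate C = 50.3%

catalyst charged = 0.00200 M

break-even = (k4 / k1) × share × catalyst charged = 0.0211 M

This is the break-even by-product, the concentration at which by-product and catalyst intermediate C, at that share, take substrate equally fast. Counting finished passes, the by-product present is one per catalyst for its first pass, plus one per substrate through the cycle, minus one per side product. I tried a side share of 25.0% at the midpoint of the substrate:

by-product = catalyst charged + (substrate charged / 2) × (1 − 2 × trial share) = 0.00700 M

side share = by-product / (by-product + break-even) = 24.9%

The trial came back almost unchanged. Capture at catalyst intermediate C, roughly pseudo-first-order at that share, gives substrate a lifetime of 0.590 d, and the run is far longer, so I committed to substrate gone, side product 24.9% and target 75.1%, the same after the long wait. I decided to charge more free catalyst next, because by-product at a third of break-even still gave a reckoned side share of a quarter, and at a fixed share of catalyst as intermediate C break-even rises with the catalyst charged.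

The forecast said all of the substrate has reacted, with conversion 100%, target 77%, side product 23% and 77% target after the long wait; its split “sends about a quarter of the substrate to side product”. My side product stood 1.9 percentage points above the forecast's.

The flask gave all of the substrate has reacted: conversion 100%, target 73.9%, side product 26.1%, and 73.9% target after the long wait. At 1.00 d this flask held 49.1% of its catalyst as intermediate C, so break-even read 0.0206 M against by-product at 0.00878 M. The neighbour flask took 17 mol% of free catalyst, which is 0.00340 M, and at the same reckoned share its break-even came to 0.0358 M. A trial share of 20.0% gave by-product 0.00940 M and side share 20.8%. That neighbour flask gave target 78.7% and side product 21.3%.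

All constants were drawn at random within sensible limits; the result is computed.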